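In the gamma run E is slow to leave: it reads 38.8% at 6.00 min and still 9.7% at 50.0 min.

| flask | X | J | remark | time |
|---|---|---|---|---|
| beta | 0.50 M | 0.20 M | run made earlier |  |
| gamma | 0.50 M | 0.45 M | run made earlier |  |
| zeta | 0.25 M | 0.30 M | run made earlier |  |
| flask | 0.50 M | 0.300 M |  | 2.5 h |

- beta (time / min: E / %, X / %): 1.33: 12.2, 87.8; 3.00: 18.6, 78.6; 6.00: 21.0, 74.6; 12.0: 17.8, 74.9; 20.0: 15.6, 72.7; 50.0: 5.9, 66.9; 90.0: 3.3, 65.7
- gamma (time / min: E / %, X / %): 1.33: 24.7, 74.2; 3.00: 35.3, 61.6; 6.00: 38.8, 54.8; 12.0: 31.7, 52.3; 20.0: 24.9, 50.6; 50.0: 9.7, 45.8; 90.0: 2.8, 41.6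
- zeta (time / min: E / %, X / %): 1.33: 20.8, 80.1; 4.00: 34.1, 65.6; 12.0: 31.3, 54.0; 30.0: 19.4, 49.8; 90.0: 5.1, 40.9

(readings scatter by 1 percentage point)

1. time, not beyond 2.5 h, at which the flask holds most E
2. the amount of E, in percent of the X charged, at that time

- the numbers in the tables scatter with a standard deviation of 1 percentage point

So we reckon with two rates. We take the making of E to go with [X][J] and its unmaking with [E]. At a peak the two are equal, so we expect roughly one quotient there. We reckon with what is left: J is not among the readings, so we count each unit of [E] as taken off both charges, and that is rough, since X and E together read 93.6% at the highest gamma reading of E. The highest beta reading gives 2.80 M⁻¹ and the highest gamma reading 2.48 M⁻¹. Their mean is our peak quotient, [E] over the product of the two charges less [E], 2.64 M⁻¹. Solved for this flask, where J is the limiting reagent, it gives [E] = 0.145 M, or 29.0% of the X charged. It gives no time.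

The forecast, made separately by stepping the flask through, says 28.5% (26.5% to 30.5%) at 0.11 h (0.08 h to 0.14 h), holding that “J must also die on its own”.

The flask gives 28.6% at 0.0915 h, earlier than the forecast's time.

    X + J ⇌ E (K = 5.40 M⁻¹, k = 0.730 M⁻¹ min⁻¹)
    E → L (k = 0.0390 min⁻¹)
    2 J → G (k = 0.100 M⁻¹ min⁻¹)

Now we charge 2.0 M of X with the same J, which is 0.150 equiv of J to X. The peak quotient then gives 12.3% of the X charged, and that flask holds at most 12.1% of E.

The data stem from a simulated flask on assumed constants.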